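Thursday's run shows how long E lasts, and Monday's shows how fast D is fed into it. The question is what fraction of the D charge stands as E after 50 h at the four charges of G.

all flasks: D 0.052 M

| flask | G | remark | time | volume of the second phase over the first |
|---|---|---|---|---|
| Monday's | 0.071 M | run made earlier |  |  |
| Thursday's | 0.65 M | run made earlier |  |  |
| summer | 0.0600 M |  | 50 h | 1.0 |
| autumn | 0.150 M |  | 50 h | 1.0 |
| dusk | 0.250 M |  | 50 h | 1.0 |
| dawn | 0.500 M |  | 50 h | 1.0 |

| run | time / h | E / % | D / % |
|---|---|---|---|
| Monday's | 6.00 | 13.8 | 86.4 |
| Monday's | 12.0 | 22.5 | 74.5 |
| Monday's | 20.0 | 29.2 | 62.3 |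
| Monday's | 25.0 | 32.1 | 55.7 |
| Thursday's | 3.00 | 44.3 | 54.5 |
| Thursday's | 8.00 | 74.9 | 14.2 |
| Thursday's | 15.0 | 74.2 | 2.4 |
| Thursday's | 25.0 | 61.4 | 0 |

(readings scatter by 0.3 percentage points)

- charges count per volume of the first phase; a concentration in a rate is the amount of a species over the volume of its own phase; every rate counts per litre of the first phase
- the earlier runs hold the two phases in the same ratio of volumes as the flask asked about
- a reading or a percentage of E counts all its forms, free or not
- "hardly changes" means that all values lie within two and a half points (for a concentration: within two and a half percent of the largest)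

- amount of E at the end, in percent of the D charged for summer, autumn, dusk, dawn, in this order
- how that number moves from the first to the last of them (falls all the way / falls, then rises / hardly changes / rises, then falls / rises all the way)

How long does E last? Between 15.0 h and 25.0 h of Thursday's run, D is down to 2.4% and then 0%, so D plus E falls from 76.6 to 61.4 percent of the charge. Read as a first-order decay, that gives the lifetime of E, 45.2 h, a time constant close to the 50 h asked about.

How fast is E fed, then? D's first-order constant is 0.0231 h⁻¹ on Monday and 0.269 h⁻¹ on Thursday, a factor of 11.6. The charges of G differ by 9.15, but if one G is used per D, the mean G left over those intervals is 0.0559 M on Monday and 0.616 M on Thursday, a factor of 11.0. That factor stands close to the one between the constants, so D's constant is read as pseudo-first-order in the G left, and Monday's readings give a second-order constant of 0.413 M⁻¹ h⁻¹.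

What stands at the end? In dawn, D's constant, reckoned at the charge of G less half of D's, is 0.196 h⁻¹, so D's time constant of 5.10 h is shorter than the lifetime of E, and E is reckoned to form early and then decay. In summer, G is 1.15 times D, so the second-order balance is used, and it reckons 0.426 of D unused at the end. Autumn's constant for D is reckoned as 0.0512 h⁻¹ and dusk's as 0.0925 h⁻¹, and the formula for two first-order steps in a row then gives fractions of the charge standing as E of 0.321, 0.446, 0.422 and 0.373, in the order summer, autumn, dusk, dawn.

The forecast, resting on “a first-order loss of E”, gives 28.5%, 41%, 39.6% and 35%, a shape of rises, then falls, and its second value stands below this reckoning's 0.446.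

The flask gives 29.7%, 42.4%, 41.1% and 36.5%, also rises, then falls, turning at 0.17 M of G, and its second value too stands below the reckoned one.

    L ⇌ G, rate k1*([L] - [G]/K1) per volume of the first phase (partition coefficient = 1.80, kL = 0.0150 min⁻¹)
    D + L → E (k = 0.0200 M⁻¹ min⁻¹)
    E ⇌ X, rate k3*([E] - [X]/K3) per volume of the first phase (partition coefficient = 1.70, kL = 0.0200 min⁻¹)
    E → J (k = 8.70 × 10⁻⁴ min⁻¹)
    E → Q (k = 1.60 × 10⁻⁴ min⁻¹)

In summer at 50.0 h, the step from D + L to E has a half-life of D of 54 h, which is a time constant of 78.5 h, longer than the lifetime 45.2 h of E. With 42.5% of the charge standing as D and 29.7% as E, summer's E is then made at 0.00541 h⁻¹ of the charge, less than the 0.00656 h⁻¹ it loses.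

Readings and results were computed from invented constants, noise included.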